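**Plan**
- Retrosynthesis: the two phenolic O–H groups are closed into a cyclic carbonate and the benzene ring is taken back to its cis-2,3-dihydro form. The ring bonds C1–C2 and C3–C4 are then cut.
- Enabling feature: C2 and C3 of the benzene ring carry vicinal oxygens next to the C1 ester, so they are an enediol, supplied as vinylene carbonate. C1–C6–C5–C4 is the diene of a 2-pyrone whose C3 (target C1) already bears the ester and whose O1–C2 bridge leaves as CO2.
- Forward: the C24 chain is joined first by esterifying 2-oxo-2H-pyran-3-carboxylic acid. The only ring of the target then arises as a cyclohexa-1,3-diene by [4+2] cycloaddition and CO2 extrusion, is aromatised with DDQ, and the carbonate is hydrolysed last.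
- Stereochemistry: the target is achiral. The two cis carbinol centres made in the cycloaddition (suprafacial addition of a cyclic Z-alkene) are transient and vanish on aromatisation. The 1,2,3-pattern follows from connectivity because the dienophile is symmetric.

Key step: step 2

Assumption: 2-oxo-2H-pyran-3-carboxylic acid is taken as a purchasable building block, so the pyrone ring is not built in the main route; a ring synthesis from malonate is given as the fallback to step 1.

**Step 1**
Reactants: 1 2-oxo-2H-pyran-3-carboxylic acid; 2 1-tetracosanol
Product: 4 tetracosyl 2-oxo-2H-pyran-3-carboxylate, via 2-oxo-2H-pyran-3-carbonyl chloride 3 (not isolated)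
Conditions: (COCl)2 (1.3 equiv), DMF (cat.), CH2Cl2, 0 °C to rt; evaporate; then 2 (0.9 equiv), 2,6-lutidine (1.5 equiv), toluene, 45 °C
Reagents that add atoms: none
Why: Acyl chloride formation through the DMF-derived chloroiminium salt, followed by nucleophilic acyl substitution by the primary alcohol, is a standard esterification, and the hindered base 2,6-lutidine takes up HCl without adding to C6 of the electron-poor pyrone.

**Step 2**
Reactants: 4 tetracosyl 2-oxo-2H-pyran-3-carboxylate; 5 vinylene carbonate (1,3-dioxol-2-one)
Product: 7 tetracosyl cis-2-oxo-3a,7a-dihydro-1,3-benzodioxole-4-carboxylate (racemic), via bridged lactone cycloadduct 6 (not isolated)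
Conditions: 5 (3 equiv), BHT (1 mol %), degassed mesitylene (0.1 M), sealed tube, 140–150 °C, Ar; stopped when 4 is consumed; rapid chromatography on deactivated silica
Reagents that add atoms: none
Why: The 3-carboxylate lowers the LUMO of the pyrone diene (C3=C4–C5=C6), which pairs with the HOMO of the enediol carbonate in a concerted, suprafacial inverse-electron-demand Diels–Alder reaction across C3 and C6; the bridged lactone 6 (endo and exo isomers, which converge) then expels its O1–C2 bridge as CO2 in a retro-[4+2] at the same temperature and leaves cyclohexa-1,3-diene 7. The closest known reaction type is the tandem cycloaddition/CO2 extrusion of 2-pyrone-3-carboxylates with enol ethers and ketene acetals, together with the thermal Diels–Alder chemistry of vinylene carbonate. The six-membered carbocycle is closed by intermolecular [4+2] cycloaddition, and both ring bonds (C1–C2 and C3–C4 of the target) are made in the one pericyclic event. The two new carbinol stereocentres should be cis because the Z geometry locked in the five-membered dienophile is carried over suprafacially; they are racemic and are removed in step 3. No regiochemistry arises with the symmetric dienophile, so only chemoselectivity is needed: pyrone 4, with its additional lactone carbonyl, is a much better inverse-demand diene than product 7, and the neutral medium, the radical inhibitor, the dilution and the capped excess of 5 should hold back elimination across the allylic carbonate, polymerisation of 5, dimerisation of 7 and a second cycloaddition.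

**Step 3**
Reactants: 7 tetracosyl cis-2-oxo-3a,7a-dihydro-1,3-benzodioxole-4-carboxylate
Product: 8 tetracosyl 2-oxo-1,3-benzodioxole-4-carboxylate
Conditions: DDQ (1.2 equiv), benzene, 60 °C; hydroquinone filtered off, filtrate concentrated and used promptly
Reagents that add atoms: none
Why: In this quinone dehydrogenation DDQ should abstract hydride from C3a–H, whose cyclohexadienyl cation places no charge on the ester-bearing carbon and is flanked by oxygen, and loss of the C7a proton then gives the arene while the aprotic medium leaves carbonate and ester untouched.

**Step 4**
Reactants: 8 tetracosyl 2-oxo-1,3-benzodioxole-4-carboxylate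
Product: 9 Gentiside K (tetracosyl 2,3-dihydroxybenzoate)
Conditions: dilute aq NaHCO3 (0.2 equiv), THF, 0 °C to rt, Ar; then pH 4 (aq NaH2PO4); recrystallisation
Reagents that add atoms: none
Why: The strained diaryl carbonate of a catechol undergoes hydrolysis (nucleophilic acyl substitution, then decarboxylation of the aryl hydrogen carbonate) under conditions far too mild to saponify the long-chain benzoate, and exclusion of air keeps the catechol from oxidising.

**Compound list**
1 | 2-oxo-2H-pyran-3-carboxylic acid | O=C(O)C1=CC=COC1=O | starting material
2 | 1-tetracosanol | CCCCCCCCCCCCCCCCCCCCCCCCO | starting material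
3 | 2-oxo-2H-pyran-3-carbonyl chloride | O=C(Cl)C1=CC=COC1=O | intermediate (not isolated)
4 | tetracosyl 2-oxo-2H-pyran-3-carboxylate | O=C1OC=CC=C1C(=O)OCCCCCCCCCCCCCCCCCCCCCCCC | intermediate
5 | vinylene carbonate (1,3-dioxol-2-one) | O=C1OC=CO1 | starting material
6 | tetracosyl 4,9-dioxo-3,5,8-trioxatricyclo[5.2.2.0(2,6)]undec-10-ene-1-carboxylate, bridged lactone cycloadduct with cis-fused carbonate (racemic endo/exo mixture; isomer with the carbonate syn to the C10=C11 bridge drawn) | O=C1O[C@@H]2C=C[C@@]1(C(=O)OCCCCCCCCCCCCCCCCCCCCCCCC)[C@H]3OC(=O)O[C@H]32 | intermediate (not isolated)
7 | tetracosyl cis-2-oxo-3a,7a-dihydro-1,3-benzodioxole-4-carboxylate (racemic, one enantiomer drawn) | O=C1O[C@H]2C=CC=C(C(=O)OCCCCCCCCCCCCCCCCCCCCCCCC)[C@H]2O1 | intermediate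
8 | tetracosyl 2-oxo-1,3-benzodioxole-4-carboxylate (cyclic carbonate of the target) | O=C1Oc2cccc(C(=O)OCCCCCCCCCCCCCCCCCCCCCCCC)c2O1 | intermediate
9 | Gentiside K, tetracosyl 2,3-dihydroxybenzoate | CCCCCCCCCCCCCCCCCCCCCCCCOC(=O)c1cccc(O)c1O | target

Total step count: 4
Longest linear sequence: 4 steps (1 → 4 → 7 → 8 → 9)

**Steps most likely to fail**

Step 2. The cycloaddition may be so slow that other processes outrun it: polymerisation of the dienophile, [4+2] dimerisation of the product diene, a second addition of the dienophile, or thermal elimination across the allylic carbonate with aromatisation to a monophenol. The fallback gives up the cycloaddition and joins the chain to a preformed catechol acid. It sets out from 2, which is heated with 48% aqueous HBr and catalytic Bu4NBr at 110 °C to give 1-bromotetracosane F1. F1 then alkylates the carboxylate of commercial 2,3-dihydroxybenzoic acid (KHCO3, DMF/THF, 65 °C). Bicarbonate ionises only the carboxylic acid, so the phenols should remain unalkylated. The route is rejoined at 9.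

Step 3. Hydride transfer from the electron-poor diene may be slow, and the acidic hydroquinone may instead promote ionisation of the allylic carbonate, so that the ring aromatises by loss of oxygen instead of hydrogen. The fallback removes the carbonate first and oxidises an alcohol instead of a C–H bond. It sets out from 7, which is opened with LiOH (2 equiv) in THF/H2O at 0 °C, kept cold and short to avoid vinylogous elimination. This gives tetracosyl cis-5,6-dihydroxycyclohexa-1,3-diene-1-carboxylate F2, the long-chain analogue of the isolable cis-dihydrodiols of benzoate esters. Allylic alcohol oxidation with MnO2 in CH2Cl2 at rt should take the less hindered C5 carbinol to tetracosyl 6-hydroxy-5-oxocyclohexa-1,3-diene-1-carboxylate F3. F3 is a keto tautomer of the catechol and should enolise at once. A wash with aqueous Na2S2O4 returns any over-oxidised o-quinone. The route is rejoined at 9.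

Step 1. Chloride, base or alcohol may attack the electron-poor pyrone (at C6 or the lactone carbonyl, with ring opening) during acyl chloride formation or acylation, and the C24 alcohol may dissolve poorly. The fallback builds the pyrone ring after the ester is in place. It sets out from 2, which is coupled with mono-tert-butyl malonate (EDC·HCl, cat. DMAP, CH2Cl2) to give tert-butyl tetracosyl malonate F4. Knoevenagel-type condensation with 1,1,3,3-tetramethoxypropane (Ac2O, cat. ZnCl2, 100 °C) should give tert-butyl tetracosyl 2-[(2E)-3-methoxyprop-2-en-1-ylidene]malonate F5. Warm formic acid (70 °C) then cleaves the tert-butyl ester and closes the lactone onto the enol ether terminus with loss of isobutene and methanol. The route is rejoined at 4.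

**Further compounds**
F1 | step 2 | 1-bromotetracosane | CCCCCCCCCCCCCCCCCCCCCCCCBr
F2 | step 3 | tetracosyl cis-5,6-dihydroxycyclohexa-1,3-diene-1-carboxylate (racemic, one enantiomer drawn) | O[C@H]1C=CC=C(C(=O)OCCCCCCCCCCCCCCCCCCCCCCCC)[C@H]1O
F3 | step 3 | tetracosyl 6-hydroxy-5-oxocyclohexa-1,3-diene-1-carboxylate (transient keto tautomer, racemic, one enantiomer drawn) | O=C1C=CC=C(C(=O)OCCCCCCCCCCCCCCCCCCCCCCCC)[C@H]1O
F4 | step 1 | tert-butyl tetracosyl malonate | CC(C)(C)OC(=O)CC(=O)OCCCCCCCCCCCCCCCCCCCCCCCC
F5 | step 1 | tert-butyl tetracosyl 2-[(2E)-3-methoxyprop-2-en-1-ylidene]malonate (mixture of isomers about the malonate double bond) | CO/C=C/C=C(C(=O)OC(C)(C)C)C(=O)OCCCCCCCCCCCCCCCCCCCCCCCC
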